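**Plan**

- Retrosynthesis: cut (a) the aryl–vinyl C–C bond of the propenal chain (Heck reaction, Br as placeholder), (b) the O–CH3 bond of the 4-methoxy group on the trimethoxyphenyl ring (a free phenol serves as activating helper), then (c) both C–O bonds of the dioxane ring at once (O1–C2 and C3–O4 of 7). This leaves o-quinone 5 (from catechol 2) and (E)-propenylphenol 4.
- Enabling feature: the dioxane ring is a catechol O–C(ar)=C(ar)–O unit, the reduced form of an o-quinone O=C–C=O heterodiene, bridged by a CH(aryl)–CH(CH3) unit with trans substituents, i.e. an (E)-1-arylpropene. The para oxygen of that aryl ring, kept as OH, makes C-β nucleophilic and the benzylic carbon a p-quinone methide electrophile.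
- Forward: both benzene rings are bought. A Dakin oxidation gives catechol 2 and a double-bond migration gives 4. The dioxane ring is closed last by a catalytic enantioselective oxidative formal hetero-[4+2] union, then O-methylation and a Heck reaction with an acrolein acetal finish the target.
- Stereochemistry: the CH(CH3) centre is set by a chiral phosphoric acid in the first C–O bond formation. The CH(aryl) centre follows by substrate control (trans, diequatorial, equilibrating through the quinone methide). The (E)-enal comes from the Heck step.

Key step: step 3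

Assumptions: compounds 1 and 3 are taken as commercial. The enantiomer of the phosphoric acid catalyst that leads to the (2S,3S) series is to be assigned by a test reaction.

**Route**

Step 1
Reactants: 1 5-bromo-2-hydroxy-3-methoxybenzaldehyde
Product: 2 5-bromo-3-methoxybenzene-1,2-diol
Conditions: 30% H2O2, 1 M NaOH, THF/H2O, 0 °C → rt, N2; then 2 M HCl
Reagents that add atoms: hydrogen peroxide, OO
Why: Dakin oxidation, in which hydroperoxide adds to the ortho-hydroxy aldehyde, the electron-rich aryl group migrates to oxygen and the aryl formate is hydrolysed in situ, so the formyl group becomes the second phenol oxygen while the aryl bromide is untouched.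

Step 2
Reactants: 3 4-allyl-2,6-dimethoxyphenol
Product: 4 2,6-dimethoxy-4-[(1E)-prop-1-en-1-yl]phenol
Conditions: [RuClH(CO)(PPh3)3] (1 mol %), toluene, 80 °C
Reagents that add atoms: none
Why: Ruthenium hydride-catalysed double-bond migration (hydrometalation/β-hydride elimination) moves the allyl double bond into conjugation with the arene and should give the thermodynamically favoured (E)-propenyl isomer.

Step 3
Reactants: 2 5-bromo-3-methoxybenzene-1,2-diol; 4 2,6-dimethoxy-4-[(1E)-prop-1-en-1-yl]phenol
Product: 7 4-[(2S,3S)-7-bromo-5-methoxy-3-methyl-2,3-dihydro-1,4-benzodioxin-2-yl]-2,6-dimethoxyphenol, via o-quinone 5 (not isolated), via p-quinone methide 6 (not isolated)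
Conditions: 2, Ag2O, Na2SO4, CH2Cl2, 0 °C, filtration through Celite under argon; filtrate added to 4, TRIP (10 mol %, enantiomer chosen for the 2S,3S configuration of 7), 4 Å MS, toluene, −40 °C → −20 °C
Reagents that add atoms: none
Why: Proposed new method: silver(I) oxide dehydrogenates catechol 2 to o-quinone 5, whose O=C–C=O unit then acts as an electron-poor 1,4-dioxadiene toward the electron-rich (E)-alkene of 4 in a stepwise formal inverse-demand hetero-[4+2] addition under bifunctional phosphoric acid catalysis (P–OH on the more basic C-1 carbonyl of 5, P=O on the phenolic OH of 4): C-β of 4 attacks the oxygen on C-2 of 5, the catechol ring aromatises, and the resulting p-quinone methide 6 is captured by the neighbouring phenol in a 6-exo-trig oxa-1,6-addition. The closest known reaction types are the racemic silver(I) oxide-mediated oxidative coupling of catechols with 4-propenylphenols and the thermal o-quinone hetero-Diels–Alder reaction, both giving trans-1,4-benzodioxanes, and phosphoric acid-catalysed enantioselective formal cycloadditions of hydroxystyrenes with quinone-type acceptors through transient quinone methides; the enantioselective union of an o-quinone with a 4-hydroxystyrene has not been shown. The methyl-bearing stereocentre (C-3) should be set under catalyst control in the first C–O bond formation, on the Si face of C-β inside the hydrogen-bonded assembly, and the aryl-bearing stereocentre (C-2) under substrate control, since the chair-like closure places aryl and methyl trans-diequatorial and any cis isomer can return through acid-reversible reopening to 6, which leaves C-3 untouched. The step needs regioselectivity (the oxygen flanked by OMe must bond to CHMe), and this is secured by the 3-methoxy and 5-bromo donors, which are conjugated with the C-1 carbonyl only, so that this oxygen is the one protonated by the catalyst and ends as the phenol nucleophile while the C-2 oxygen is the electrophilic terminus. Chemoselectivity for O,O-addition over carbocyclic Diels–Alder addition or C-alkylation of the quinone ring is favoured by the electron-rich alkene, and the quinone is made in a separate stage and filtered from silver so that no oxidant meets the catalyst or the free phenol 4. The absolute sense of induction cannot be predicted with confidence, which is why the catalyst enantiomer is left open.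

Step 4
Reactants: 7 4-[(2S,3S)-7-bromo-5-methoxy-3-methyl-2,3-dihydro-1,4-benzodioxin-2-yl]-2,6-dimethoxyphenol
Product: 8 (2S,3S)-7-bromo-5-methoxy-3-methyl-2-(3,4,5-trimethoxyphenyl)-2,3-dihydro-1,4-benzodioxine
Conditions: MeI, K2CO3, acetone, rt
Reagents that add atoms: iodomethane, CI
Why: Williamson O-methylation of the only free phenol (SN2 on iodomethane) caps the activating hydroxyl as the fourth aryl methoxy group; the stereocentres are not involved, and fast capture of the phenoxide should pre-empt a retro-oxa-Michael opening of the benzylic ether.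

Step 5
Reactants: 8 (2S,3S)-7-bromo-5-methoxy-3-methyl-2-(3,4,5-trimethoxyphenyl)-2,3-dihydro-1,4-benzodioxine
Product: 10 (2E)-3-[(2S,3S)-8-methoxy-2-methyl-3-(3,4,5-trimethoxyphenyl)-2,3-dihydro-1,4-benzodioxin-6-yl]prop-2-enal (target), via diethyl acetal 9 (not isolated)
Conditions: 3,3-diethoxyprop-1-ene, Pd(OAc)2 (5 mol %), nBu4NOAc, K2CO3, KCl, DMF, 90 °C; then 2 M HCl, rt
Reagents that add atoms: 3,3-diethoxyprop-1-ene (acrolein diethyl acetal), C=CC(OCC)OCC; water, O
Why: Heck reaction of the aryl bromide with acrolein diethyl acetal (oxidative addition, syn-carbopalladation at the terminal carbon, syn-β-hydride elimination on the benzylic side under tetraalkylammonium acetate conditions) should give the (E)-cinnamyl acetal 9, which dilute acid hydrolyses to the (E)-enal without touching the benzodioxane stereocentres, since no free para-hydroxyl remains to open the benzylic ether.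

**Compound list**

1 | 5-bromo-2-hydroxy-3-methoxybenzaldehyde | COc1cc(Br)cc(C=O)c1O | starting material
2 | 5-bromo-3-methoxybenzene-1,2-diol | COc1cc(Br)cc(O)c1O | intermediate
3 | 4-allyl-2,6-dimethoxyphenol | COc1cc(CC=C)cc(OC)c1O | starting material
4 | 2,6-dimethoxy-4-[(1E)-prop-1-en-1-yl]phenol | COc1cc(/C=C/C)cc(OC)c1O | intermediate
5 | 5-bromo-3-methoxycyclohexa-3,5-diene-1,2-dione (o-quinone, not isolated) | COC1=CC(Br)=CC(=O)C1=O | intermediate
6 | 4-[(2S)-2-(4-bromo-2-hydroxy-6-methoxyphenoxy)propylidene]-2,6-dimethoxycyclohexa-2,5-dien-1-one (p-quinone methide, not isolated) | C[C@H](Oc1c(O)cc(Br)cc1OC)C=C1C=C(OC)C(=O)C(OC)=C1 | intermediate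
7 | 4-[(2S,3S)-7-bromo-5-methoxy-3-methyl-2,3-dihydro-1,4-benzodioxin-2-yl]-2,6-dimethoxyphenol | COc1cc([C@@H]2Oc3cc(Br)cc(OC)c3O[C@H]2C)cc(OC)c1O | intermediate
8 | (2S,3S)-7-bromo-5-methoxy-3-methyl-2-(3,4,5-trimethoxyphenyl)-2,3-dihydro-1,4-benzodioxine | COc1cc([C@@H]2Oc3cc(Br)cc(OC)c3O[C@H]2C)cc(OC)c1OC | intermediate
9 | (2S,3S)-6-[(1E)-3,3-diethoxyprop-1-en-1-yl]-8-methoxy-2-methyl-3-(3,4,5-trimethoxyphenyl)-2,3-dihydro-1,4-benzodioxine (not isolated) | COc1cc([C@@H]2Oc3cc(/C=C/C(OCC)OCC)cc(OC)c3O[C@H]2C)cc(OC)c1OC | intermediate
10 | (2E)-3-[(2S,3S)-8-methoxy-2-methyl-3-(3,4,5-trimethoxyphenyl)-2,3-dihydro-1,4-benzodioxin-6-yl]prop-2-enal | COc1cc([C@@H]2Oc3cc(/C=C/C=O)cc(OC)c3O[C@H]2C)cc(OC)c1OC | target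

**Summary**

Total step count: 5. Longest linear sequence: 4 steps (1 → 2 → 7 → 8 → 10, or 3 → 4 → 7 → 8 → 10).

**Steps most likely to fail**

Step 3 (proposed new method). The first C–O bond formation may proceed without face selectivity if the uncatalysed addition outruns the catalysed one. The wrong quinone oxygen may react first. Electron transfer from 4 to the quinone may divert material into oxidative homocoupling. The fallback uses known chemistry, sets out from 1 and comes back at 8. Mitsunobu etherification of phenol 1 with methyl (R)-lactate (PPh3, DIAD, THF) proceeds with inversion and gives methyl (2S)-2-(4-bromo-2-formyl-6-methoxyphenoxy)propanoate F1. Baeyer–Villiger oxidation (mCPBA, CH2Cl2) gives methyl (2S)-2-[4-bromo-2-(formyloxy)-6-methoxyphenoxy]propanoate F2. Acid-catalysed methanolysis (TsOH, MeOH) frees methyl (2S)-2-(4-bromo-2-hydroxy-6-methoxyphenoxy)propanoate F3, which on heating with TsOH in toluene lactonises to (3S)-7-bromo-5-methoxy-3-methyl-1,4-benzodioxin-2(3H)-one F4. Addition of 3,4,5-trimethoxyphenylmagnesium bromide at −78 °C opens the lactone to (2S)-2-(4-bromo-2-hydroxy-6-methoxyphenoxy)-1-(3,4,5-trimethoxyphenyl)propan-1-one F5. NaBH4 reduces this to (2S)-2-(4-bromo-2-hydroxy-6-methoxyphenoxy)-1-(3,4,5-trimethoxyphenyl)propan-1-ol F6 as a mixture of carbinol epimers. TsOH in CH2Cl2 then ionises the benzylic alcohol, and the cation is captured by the phenol under thermodynamic control to give the trans-benzodioxane 8, the lactate-derived centre fixing the absolute configuration.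

Step 5. Oxidative addition of the electron-rich aryl bromide may be slow, and β-hydride elimination may occur toward the acetal carbon, which after hydrolysis leads to the saturated ester oxidation level. The fallback sets out from 8 and comes back at 10. Bromine–lithium exchange (nBuLi, THF, −78 °C) and formylation with DMF give (2S,3S)-8-methoxy-2-methyl-3-(3,4,5-trimethoxyphenyl)-2,3-dihydro-1,4-benzodioxine-6-carbaldehyde F7. A Wittig two-carbon homologation with (triphenylphosphoranylidene)acetaldehyde (toluene, 80 °C) should then give 10 as the (E)-enal.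

Step 1. The electron-rich catecholate may be over-oxidised by alkaline peroxide or air, with quinone formation and ring degradation. The fallback sets out from 1 and comes back at 2. Baeyer–Villiger oxidation with mCPBA in CH2Cl2, without base, gives 5-bromo-2-hydroxy-3-methoxyphenyl formate F8, which is isolated. Acid-catalysed methanolysis under argon then cleaves it to 2.

**Further compounds**

F1 | step 3 | methyl (2S)-2-(4-bromo-2-formyl-6-methoxyphenoxy)propanoate | C[C@H](Oc1c(C=O)cc(Br)cc1OC)C(=O)OC
F2 | step 3 | methyl (2S)-2-[4-bromo-2-(formyloxy)-6-methoxyphenoxy]propanoate | C[C@H](Oc1c(OC=O)cc(Br)cc1OC)C(=O)OC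
F3 | step 3 | methyl (2S)-2-(4-bromo-2-hydroxy-6-methoxyphenoxy)propanoate | C[C@H](Oc1c(O)cc(Br)cc1OC)C(=O)OC
F4 | step 3 | (3S)-7-bromo-5-methoxy-3-methyl-1,4-benzodioxin-2(3H)-one | C[C@@H]1Oc2c(OC)cc(Br)cc2OC1=O
F5 | step 3 | (2S)-2-(4-bromo-2-hydroxy-6-methoxyphenoxy)-1-(3,4,5-trimethoxyphenyl)propan-1-one | C[C@H](Oc1c(O)cc(Br)cc1OC)C(=O)c1cc(OC)c(OC)c(OC)c1
F6 | step 3 | (2S)-2-(4-bromo-2-hydroxy-6-methoxyphenoxy)-1-(3,4,5-trimethoxyphenyl)propan-1-ol (carbinol epimers) | C[C@H](Oc1c(O)cc(Br)cc1OC)C(O)c1cc(OC)c(OC)c(OC)c1
F7 | step 5 | (2S,3S)-8-methoxy-2-methyl-3-(3,4,5-trimethoxyphenyl)-2,3-dihydro-1,4-benzodioxine-6-carbaldehyde | COc1cc([C@@H]2Oc3cc(C=O)cc(OC)c3O[C@H]2C)cc(OC)c1OC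
F8 | step 1 | 5-bromo-2-hydroxy-3-methoxyphenyl formate | COc1cc(Br)cc(OC=O)c1O
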